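**Open the ledger.** Count the starting material. It is the limiting reagent, 120 mM in oak against 144 mM of reagent, more than the charge needs, so write each entry as a fraction of that charge. Cedar repeats the oak charge, so read the oak run for it.

the same everywhere: starting material 120 mM
- oak: reagent 144 mM
- alder: reagent 220 mM
- cedar: reagent 144 mM; time 450 s

| run | time / s | [target] / mM |
|---|---|---|
| oak run | 14 | 10.6 |
| oak run | 42 | 25.6 |
| oak run | 79 | 40.2 |
| oak run | 130 | 52.2 |
| oak run | 180 | 59.1 |
| alder run | 14 | 18.1 |
| alder run | 42 | 42.6 |
| alder run | 79 | 61.5 |
| alder run | 130 | 75.7 |
| alder run | 180 | 83.0 |

(scatter of a reading: 0.4 mM)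

- how the opening rate goes with [reagent] round the charge of the oak run: the exponent of the rate at two percent of starting material gone to target
- target in the cedar run at 450 s, as a share of the starting material charged

- Overall: starting material + reagent -> target.
- Constant volume, constant temperature.
- What is held in complexes is read along with the free species.
- "The second partner" is reagent.
- An order is taken over about fifteen percent of the charge, up and down.

**The opening.** Take the first readings of alder and oak, which give an exponent of 1.26 for reagent, but only as a rough reading, taken across the whole step from 144 mM to 220 mM.

**The far end.** Book 0.492 as target in oak at 180 s. Then draw two chords through the oak readings, 0.00329 s⁻¹ at 0.274 and 0.00115 s⁻¹ at 0.464, and suppose that the rate goes as the square of the gap below a ceiling, which puts the ceiling at 0.738. Define the closing constant, the steady rise of the reciprocal gap each second, as 0.0153 s⁻¹. Test it on the chord between: it predicts 0.00190 s⁻¹, and the readings give 0.00196 s⁻¹.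

**Closing the books.** From the oak gap of 0.246 at 180 s, the reckoned gap falls to half of itself in 267 s, and 270 s remain, about that long. So enter, as my estimate for cedar, 0.616 as target at 450 s, 0.122 between that and the ceiling read from oak, and 0.262 above that ceiling.

**The forecast.** It gives an exponent of 1.4, above my rough 1.26, and a share of 61%, a little under my 61.6%, and says: “The reaction is stalling short of completion”.

**The flask.** Target in cedar stands at 62.6% of the charge at 450 s, the exponent round the oak charge is 1.3, and the scheme holds a second path for starting material, to homo dimer, with a rate constant of 0.0464 L mol⁻¹ s⁻¹.

    starting material + reagent → target (0.05240 L mol⁻¹ s⁻¹)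
    starting material + 2 reagent → target + reagent (0.1520 L² mol⁻² s⁻¹)
    2 starting material → homo dimer (0.04640 L mol⁻¹ s⁻¹)
    2 starting material ⇌ idle substrate dimer, settled at all times (3.120 L mol⁻¹)

**Second flask.** Against the ceiling read from oak, cedar's gap at 450 s is 0.112, about half the oak gap at 180 s. Draw the same chords in alder, which give a ceiling of 0.923 and a closing constant of 0.0178 s⁻¹. The reciprocal gap then carries alder from a quarter of its charge to half in 49.3 s, and alder took 49.5 s.

All runs come from a simulation for substances that don't exist; the scatter is artificial.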